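**Retrosynthetic overview**

1. The target is numbered as a hydroazulene (C1–C3, C3a, C4–C8, C8a). It is cis-fused, with 3a-OH, 8a-CH3 and 3-isopropyl on one face and the 5-O-veratroyl group on the other. The ester (acid chloride, last step) and the C5 carbinol (hydroxyl-directed anti reduction) are removed first, which leaves a β-hydroxy enone.
2. Key disconnection C4–C3a: a SmI2-mediated Reformatsky-type aldol closure of a bromomethyl (Z)-enone onto the cyclopentanone carbonyl. Three features make it possible: the 1,3-dioxygen pattern C3a–OH/C5–O across the C4 methylene of the seven-membered ring (an aldol retron once C5 is a ketone), the Z C6=C7 alkene that turns the chain back toward the carbonyl, and the quaternary C8a beside C3a, which forces cis fusion.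
3. The bromo enone comes from a Z-vinyl iodide (Stille coupling with a 1-ethoxyvinyl stannane, then NBS). C8a is set by reductive alkylation of (R)-5-isopropyl-2-methylcyclopentenone with (Z)-1-bromo-3-iodobut-2-ene, anti to the isopropyl group.
4. The cyclopentenone comes from asymmetric allylation of an N-isovaleryl oxazolidinone and ring-closing metathesis. Ring order: five-membered ring first (step 5), seven-membered ring second (step 10); no protecting groups are used.

Key step: step 10

Remark: compound 1 is taken as a commercial reagent; bicyclic compounds carry azulene numbering (C3 isopropyl carbon, C3a carbinol carbon, C5 ester carbon, C8a quaternary carbon).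

**Route**

Step 1
Reactants: 1 (4R)-4-benzyl-3-(3-methylbutanoyl)-1,3-oxazolidin-2-one
Product: 3 (4R)-4-benzyl-3-[(2R)-2-(propan-2-yl)pent-4-enoyl]-1,3-oxazolidin-2-one, via sodium Z-enolate 2 (not isolated)
Conditions: NaHMDS (1.1 equiv), THF, −78 °C; allyl bromide (3 equiv), −78 → −40 °C
Reagents that add atoms: allyl bromide, C=CCBr
Why: Evans asymmetric alkylation: the chelated sodium Z-enolate should be allylated on the face opposite the benzyl group of the auxiliary, which sets the (R)-configured isopropyl-bearing carbon (C3 of the target).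

Step 2
Reactants: 3 (4R)-4-benzyl-3-[(2R)-2-(propan-2-yl)pent-4-enoyl]-1,3-oxazolidin-2-one
Product: 5 (2R)-2-(propan-2-yl)pent-4-enoic acid, via lithium peroxycarboxylate 4 (not isolated)
Conditions: LiOH, 30% H2O2, THF/H2O (3:1), 0 °C; aq. Na2SO3; HCl to pH 2
Reagents that add atoms: hydrogen peroxide, OO
Why: Lithium hydroperoxide cleavage of an Evans imide: the small hydroperoxide anion attacks the exocyclic carbonyl even beside a branched α-carbon, sulfite reduces the peracid salt, and the weakly basic conditions should leave the α-stereocentre intact.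

Step 3
Reactants: 5 (2R)-2-(propan-2-yl)pent-4-enoic acid
Product: 7 (2R)-N-methoxy-N-methyl-2-(propan-2-yl)pent-4-enamide, via acid chloride 6 (not isolated)
Conditions: (COCl)2 (1.2 equiv), DMF (cat.), CH2Cl2, 0 °C → rt; then MeNHOMe·HCl (1.3 equiv), pyridine (2.5 equiv), 0 °C → rt
Reagents that add atoms: N,O-dimethylhydroxylamine hydrochloride, CNOC.Cl
Why: Weinreb amide formation through the acid chloride: the hindered acid is activated without base (no ketene, no racemisation) and is then acylated cleanly by the amine.

Step 4
Reactants: 7 (2R)-N-methoxy-N-methyl-2-(propan-2-yl)pent-4-enamide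
Product: 8 (4R)-2-methyl-4-(propan-2-yl)hepta-1,6-dien-3-one
Conditions: isopropenylmagnesium bromide (1.5 equiv), THF, 0 °C → rt; aq. NH4Cl
Reagents that add atoms: isopropenylmagnesium bromide, C=C(C)[Mg]Br
Why: Weinreb ketone synthesis: the magnesium chelate of the tetrahedral adduct survives until work-up, so the isopropenyl ketone is released only after the Grignard reagent is quenched and neither 1,2- nor 1,4-over-addition can occur.

Step 5
Reactants: 8 (4R)-2-methyl-4-(propan-2-yl)hepta-1,6-dien-3-one
Product: 9 (5R)-2-methyl-5-(propan-2-yl)cyclopent-2-en-1-one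
Conditions: Grubbs second-generation catalyst (3 mol%), CH2Cl2 (0.02 M), 40 °C
Reagents that add atoms: none
Why: Ring-closing metathesis between the allyl and isopropenyl termini (five-membered ring, ethylene lost) is a standard entry to 2-methylcyclopent-2-enones and its neutral conditions should not touch the α-stereocentre.

Step 6
Reactants: 10 but-2-yn-1-ol
Product: 12 (2Z)-3-iodobut-2-en-1-ol, via cyclic sodium alkenylalanate 11 (not isolated)
Conditions: Red-Al (1.3 equiv), THF, 0 °C → rt; then I2 (1.3 equiv), THF, −78 → 0 °C; aq. Rochelle salt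
Reagents that add atoms: iodine, II
Why: Alkoxide-directed trans-hydroalumination of a propargylic alcohol places aluminium at C3 syn to the CH2O arm, and iodinolysis with retention should give only the Z-vinyl iodide, which later fixes the cis geometry of the ring alkene C6=C7.

Step 7
Reactants: 12 (2Z)-3-iodobut-2-en-1-ol
Product: 13 (2Z)-1-bromo-3-iodobut-2-ene
Conditions: CBr4 (1.2 equiv), PPh3 (1.25 equiv), CH2Cl2, 0 °C
Reagents that add atoms: carbon tetrabromide, BrC(Br)(Br)Br
Why: Appel bromination: SN2 displacement of the oxyphosphonium group at the primary allylic carbon, which leaves the vinyl iodide and its geometry untouched.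

Step 8
Reactants: 9 (5R)-2-methyl-5-(propan-2-yl)cyclopent-2-en-1-one; 13 (2Z)-1-bromo-3-iodobut-2-ene
Product: 15 (2R,5R)-2-[(2Z)-3-iodobut-2-en-1-yl]-2-methyl-5-(propan-2-yl)cyclopentan-1-one, via lithium enolate 14 (not isolated)
Conditions: L-Selectride (1.05 equiv), THF, −78 °C; then 13 (1.3 equiv), DMPU, −78 → −20 °C
Reagents that add atoms: none
Why: Reductive alkylation of an enone (conjugate hydride addition, then enolate C-alkylation): 1,4-reduction gives only the tetrasubstituted enolate, so the isopropyl-bearing carbon is never enolised, and the allylic bromide should enter anti to the isopropyl group on the α′-carbon, setting the quaternary centre (C8a, R) with the side chain trans to isopropyl.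

Step 9
Reactants: 15 (2R,5R)-2-[(2Z)-3-iodobut-2-en-1-yl]-2-methyl-5-(propan-2-yl)cyclopentan-1-one
Product: 17 (2R,5R)-2-[(2Z)-5-bromo-3-methyl-4-oxopent-2-en-1-yl]-2-methyl-5-(propan-2-yl)cyclopentan-1-one, via 2-ethoxydiene 16 (not isolated)
Conditions: tributyl(1-ethoxyvinyl)stannane (1.3 equiv), Pd(PPh3)4 (5 mol%), CuI (10 mol%), CsF (2 equiv), DMF, 45 °C; filter; then NBS (1.05 equiv), THF/H2O (4:1), 0 °C
Reagents that add atoms: tributyl(1-ethoxyvinyl)stannane, CCCC[Sn](CCCC)(CCCC)C(=C)OCC; N-bromosuccinimide, O=C1CCC(=O)N1Br; water, O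
Why: Stille coupling with retention of alkene geometry installs a masked acetyl group, and NBS bromination of the resulting enol ether (the most electron-rich alkene) in wet THF should deliver the bromomethyl ketone regiospecifically, so no enolisation is needed and the Z-enone never meets base.

Step 10
Reactants: 17 (2R,5R)-2-[(2Z)-5-bromo-3-methyl-4-oxopent-2-en-1-yl]-2-methyl-5-(propan-2-yl)cyclopentan-1-one
Product: 19 (3R,3aS,8aR)-3a-hydroxy-6,8a-dimethyl-3-(propan-2-yl)-2,3,3a,4,8,8a-hexahydroazulen-5(1H)-one, via samarium(III) enolate 18 (not isolated)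
Conditions: SmI2 (2.2 equiv, 0.1 M in THF), slow addition of 17 (final 0.01 M), −78 → −20 °C; aq. NH4Cl
Reagents that add atoms: none
Why: Samarium diiodide reduces the C–Br bond by two single-electron transfers much faster than it reduces either carbonyl group, giving regiospecifically the samarium(III) enolate of the methyl ketone (the cross-conjugated α′-enolate, not the extended dienolate), which adds to the ring ketone through a Sm(III)-bridged transition state and stays chelated as the aldolate until work-up. The closest known reaction type is the SmI2-mediated intramolecular Reformatsky-type aldol reaction of α-halo ketones, which is used to close medium carbocycles onto hindered carbonyl groups. The seven-membered ring closes in the 7-(enolexo)-exo-trig mode, helped by the Z-trisubstituted alkene that turns the chain back toward the carbonyl group. The new tertiary carbinol centre C3a (S) is controlled by the quaternary centre C8a: the short unsaturated tether can reach the carbonyl carbon only from the face on which it is attached, so the ring fusion must be cis (OH syn to the angular methyl), and this is also the face anti to the isopropyl group on C3. The step needs chemoselectivity (C–Br reduction before ketyl formation or enone reduction, secured by low temperature, absence of HMPA and a small excess of SmI2), regioselectivity (C4 as the nucleophilic carbon, secured by the position of the bromine) and irreversibility (the Sm(III) chelate should suppress retro-aldol cleavage and β-elimination).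

Step 11
Reactants: 19 (3R,3aS,8aR)-3a-hydroxy-6,8a-dimethyl-3-(propan-2-yl)-2,3,3a,4,8,8a-hexahydroazulen-5(1H)-one
Product: 20 (3R,3aS,5R,8aR)-6,8a-dimethyl-3-(propan-2-yl)-2,3,4,5,8,8a-hexahydro-1H-azulene-3a,5-diol
Conditions: Me4NBH(OAc)3 (5 equiv), MeCN/AcOH (1:1), −30 → 0 °C
Reagents that add atoms: none
Why: Evans–Saksena directed reduction: exchange of an acetate on boron for the C3a hydroxyl gives an alkoxyborohydride that delivers hydride intramolecularly to C5 on the face of the C3a–O bond, which should give the trans-3a,5-diol (5R) by 1,2-reduction only.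

Step 12
Reactants: 20 (3R,3aS,5R,8aR)-6,8a-dimethyl-3-(propan-2-yl)-2,3,4,5,8,8a-hexahydro-1H-azulene-3a,5-diol; 21 3,4-dimethoxybenzoyl chloride
Product: 22 (3R,3aS,5R,8aR)-3a-hydroxy-6,8a-dimethyl-3-(propan-2-yl)-1,2,3,3a,4,5,8,8a-octahydroazulen-5-yl 3,4-dimethoxybenzoate
Conditions: Et3N (3 equiv), DMAP (0.2 equiv), CH2Cl2, 0 °C → rt
Reagents that add atoms: none
Why: DMAP-catalysed acylation with an acid chloride: only the secondary allylic hydroxyl at C5 should react, because the ring-fusion hydroxyl is tertiary and flanked by the quaternary C8a and the isopropyl-bearing C3, and the C5 configuration is retained.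

**Compound list**

1 | (4R)-4-benzyl-3-(3-methylbutanoyl)-1,3-oxazolidin-2-one | CC(C)CC(=O)N1C(=O)OC[C@H]1Cc1ccccc1 | starting material
2 | sodium (1Z)-1-[(4R)-4-benzyl-2-oxo-1,3-oxazolidin-3-yl]-3-methylbut-1-en-1-olate | CC(C)/C=C(\O[Na])N1C(=O)OC[C@H]1Cc1ccccc1 | intermediate
3 | (4R)-4-benzyl-3-[(2R)-2-(propan-2-yl)pent-4-enoyl]-1,3-oxazolidin-2-one | C=CC[C@H](C(C)C)C(=O)N1C(=O)OC[C@H]1Cc1ccccc1 | intermediate
4 | lithium (2R)-2-(propan-2-yl)pent-4-eneperoxoate | C=CC[C@H](C(C)C)C(=O)O[O-].[Li+] | intermediate
5 | (2R)-2-(propan-2-yl)pent-4-enoic acid | C=CC[C@H](C(C)C)C(=O)O | intermediate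
6 | (2R)-2-(propan-2-yl)pent-4-enoyl chloride | C=CC[C@H](C(C)C)C(=O)Cl | intermediate
7 | (2R)-N-methoxy-N-methyl-2-(propan-2-yl)pent-4-enamide | C=CC[C@H](C(C)C)C(=O)N(C)OC | intermediate
8 | (4R)-2-methyl-4-(propan-2-yl)hepta-1,6-dien-3-one | C=CC[C@H](C(C)C)C(=O)C(C)=C | intermediate
9 | (5R)-2-methyl-5-(propan-2-yl)cyclopent-2-en-1-one | CC1=CC[C@H](C(C)C)C1=O | intermediate
10 | but-2-yn-1-ol | CC#CCO | starting material
11 | sodium 2,2-bis(2-methoxyethoxy)-3-methyl-2,5-dihydro-1,2-oxaluminol-2-uide (cyclic Z-alkenylalanate) | CC1=CCO[Al-]1(OCCOC)OCCOC.[Na+] | intermediate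
12 | (2Z)-3-iodobut-2-en-1-ol | OC/C=C(/C)I | intermediate
13 | (2Z)-1-bromo-3-iodobut-2-ene | BrC/C=C(/C)I | intermediate
14 | lithium (5R)-2-methyl-5-(propan-2-yl)cyclopent-1-en-1-olate | CC1=C(O[Li])[C@@H](C(C)C)CC1 | intermediate
15 | (2R,5R)-2-[(2Z)-3-iodobut-2-en-1-yl]-2-methyl-5-(propan-2-yl)cyclopentan-1-one | O=C1[C@@H](C(C)C)CC[C@]1(C)C/C=C(/C)I | intermediate
16 | (2R,5R)-2-[(2Z)-4-ethoxy-3-methylpenta-2,4-dien-1-yl]-2-methyl-5-(propan-2-yl)cyclopentan-1-one | O=C1[C@@H](C(C)C)CC[C@]1(C)C/C=C(/C)C(=C)OCC | intermediate
17 | (2R,5R)-2-[(2Z)-5-bromo-3-methyl-4-oxopent-2-en-1-yl]-2-methyl-5-(propan-2-yl)cyclopentan-1-one | O=C1[C@@H](C(C)C)CC[C@]1(C)C/C=C(/C)C(=O)CBr | intermediate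
18 | diiodosamarium(III) (3Z)-3-methyl-5-[(1R,3R)-1-methyl-2-oxo-3-(propan-2-yl)cyclopentyl]penta-1,3-dien-2-olate | O=C1[C@@H](C(C)C)CC[C@]1(C)C/C=C(/C)C(=C)O[Sm](I)I | intermediate
19 | (3R,3aS,8aR)-3a-hydroxy-6,8a-dimethyl-3-(propan-2-yl)-2,3,3a,4,8,8a-hexahydroazulen-5(1H)-one | O=C1C[C@]2(O)[C@@H](C(C)C)CC[C@]2(C)CC=C1C | intermediate
20 | (3R,3aS,5R,8aR)-6,8a-dimethyl-3-(propan-2-yl)-2,3,4,5,8,8a-hexahydro-1H-azulene-3a,5-diol | O[C@@H]1C[C@]2(O)[C@@H](C(C)C)CC[C@]2(C)CC=C1C | intermediate
21 | 3,4-dimethoxybenzoyl chloride | COc1ccc(C(=O)Cl)cc1OC | starting material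
22 | (3R,3aS,5R,8aR)-3a-hydroxy-6,8a-dimethyl-3-(propan-2-yl)-1,2,3,3a,4,5,8,8a-octahydroazulen-5-yl 3,4-dimethoxybenzoate | COc1ccc(C(=O)O[C@@H]2C[C@]3(O)[C@@H](C(C)C)CC[C@]3(C)CC=C2C)cc1OC | target

**Step count and risks**

Total step count: 12. Longest linear sequence: 10 steps (steps 1–5 and 8–12, from compound 1).

The three steps most likely to fail:

Step 10 (ring closure). The samarium enolate may be protonated before it closes the ring (reductive debromination only), or the aldolate may revert by retro-aldol cleavage, because the carbonyl carbon is flanked by a quaternary and a branched carbon. The fallback replaces the reductive metal-enolate closure by a Lewis-acid Mukaiyama aldol closure. It sets out from 17: zinc dust and chlorotrimethylsilane in THF/MeCN would reduce the C–Br bond and trap the enolate regiospecifically as the silyl dienol ether (2R,5R)-2-methyl-2-[(2Z)-3-methyl-4-(trimethylsilyloxy)penta-2,4-dien-1-yl]-5-(propan-2-yl)cyclopentan-1-one F1. TiCl4 in CH2Cl2 at −78 °C would then activate the hindered ring ketone toward intramolecular attack, and aqueous work-up comes back to the route at 19.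

Step 8 (quaternary centre). Facial discrimination in the alkylation may be poor, because the isopropyl group sits one carbon away from the reacting enolate carbon, and proton transfer between enolate and product could erode it further. The fallback sets the centre under catalyst control. It sets out from 9: L-Selectride and then allyl chloroformate would give the enol carbonate allyl (5R)-2-methyl-5-(propan-2-yl)cyclopent-1-en-1-yl carbonate F2. A palladium-catalysed decarboxylative asymmetric allylic alkylation (Pd2(dba)3, (R)-t-Bu-PHOX, the ligand enantiomer expected by analogy with 2-allyl-2-methylcycloalkanones to favour the 2R centre) would give (2R,5R)-2-methyl-5-(propan-2-yl)-2-(prop-2-en-1-yl)cyclopentan-1-one F3. Ozonolysis (O3, then PPh3) would give the aldehyde 2-[(1R,3R)-1-methyl-2-oxo-3-(propan-2-yl)cyclopentyl]acetaldehyde F4, and a Z-selective Stork–Zhao Wittig reaction with the ylide from (1-iodoethyl)triphenylphosphonium iodide (NaHMDS, THF, −78 °C) comes back to the route at 15.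

Step 11 (directed reduction). The tertiary, heavily flanked C3a hydroxyl may exchange onto boron too slowly, so that hydride delivery is not intramolecular and the ketone is either left untouched or reduced with poor facial selectivity. The fallback replaces substrate-directed delivery by reagent control and does not rely on the hydroxyl group. It sets out from 19: a Corey–Bakshi–Shibata reduction with (S)-Me-CBS and catecholborane (toluene, −78 → −40 °C), with the alkenyl carbon C6 acting as the large group, should deliver hydride to the face that gives the 5R carbinol, and it comes back to the route at 20.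

**Further compounds**

F1 | step 10 | (2R,5R)-2-methyl-2-[(2Z)-3-methyl-4-(trimethylsilyloxy)penta-2,4-dien-1-yl]-5-(propan-2-yl)cyclopentan-1-one | O=C1[C@@H](C(C)C)CC[C@]1(C)C/C=C(/C)C(=C)O[Si](C)(C)C
F2 | step 8 | allyl (5R)-2-methyl-5-(propan-2-yl)cyclopent-1-en-1-yl carbonate | C=CCOC(=O)OC1=C(C)CC[C@@H]1C(C)C
F3 | step 8 | (2R,5R)-2-methyl-5-(propan-2-yl)-2-(prop-2-en-1-yl)cyclopentan-1-one | O=C1[C@@H](C(C)C)CC[C@]1(C)CC=C
F4 | step 8 | 2-[(1R,3R)-1-methyl-2-oxo-3-(propan-2-yl)cyclopentyl]acetaldehyde | O=C1[C@@H](C(C)C)CC[C@]1(C)CC=O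
F0 | step 11 | none | none
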